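**Retrosynthetic overview** (germacranolide numbering: C1–C10 ring, lactone O–C6/C7/C11/C12 with C13 the exocyclic methylene, C14 on C10, C15 on C4)

1. Last bond made is C7–C8, by a Nozaki–Hiyama–Kishi allylation: the C8 aldehyde of an open-chain seco-aldehyde is attacked by C7, the γ-carbon of the allylchromium formed from a 3-(bromomethyl)butenolide. This closes the ten-membered carbocycle, sets C7 and C8, and moves the butenolide double bond to C11=C13, giving the fully acylated target directly.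
2. Enabling feature: the homoallylic alcohol HO–C8–C7–C11(=C13H2). The free C8 hydroxyl sits next to C7, the atom shared by the γ-lactone ring (O–C6–C7–C11–C12) and the ten-membered ring, and C11 carries the exocyclic methylene.
3. Seco-aldehyde: C9 epoxyangelate (Yamaguchi), C3 acetate, C13 bromide (Corey–Kim), C8 aldehyde. Butenolide from a C6 propargylic alcohol by hydroalumination–iodination and carbonylative lactonisation; C6 and C3 by catalytic asymmetric alkynylations; C4=C5 (Z) by syn-methylcupration of an ynoate.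
4. C1=C10 (Z) by Wittig olefination of a glycerate-derived α-alkoxy methyl ketone (C9 from the chiral pool); epoxyangelic acid by Sharpless epoxidation of angelyl alcohol.
5. Ring order: oxirane of the side-chain acid (step 2), butenolide (step 16), ten-membered carbocycle (step 25).

Key step: step 25

Remark on the chemistry (assumption): the (R,R)-ProPhenol zinc catalyst is taken to give the (S)-propargylic alcohol in step 9 and the (S,S)-ligand the (R)-alcohol in step 14; if the facial sense on these substrates is the reverse, the two ligand enantiomers are exchanged and nothing else changes.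

**Route**

Step 1
Reactants: 1 angelic acid [(2Z)-2-methylbut-2-enoic acid]
Product: 2 (2Z)-2-methylbut-2-en-1-ol
Conditions: LiAlH4, Et2O, 0 °C → rt; aq. NaOH work-up
Reagents that add atoms: none
Why: Hydride reduction of the carboxylic acid to the primary allylic alcohol leaves the trisubstituted alkene alone, so the Z geometry of angelic acid is carried into 2.

Step 2
Reactants: 2 (2Z)-2-methylbut-2-en-1-ol
Product: 3 [(2S,3R)-2,3-dimethyloxiran-2-yl]methanol
Conditions: Ti(OiPr)4 (10 mol%), L-(+)-diisopropyl tartrate (12 mol%), t-BuOOH, 4 Å molecular sieves, CH2Cl2, −20 °C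
Reagents that add atoms: tert-butyl hydroperoxide, CC(C)(C)OO
Why: Sharpless asymmetric epoxidation, in which the titanium–L-(+)-tartrate complex delivers oxygen to the alkene face that gives the (2S,3R)-epoxy alcohol, the cis relationship of CH2OH and the C3 methyl coming from the Z-alkene.

Step 3
Reactants: 3 [(2S,3R)-2,3-dimethyloxiran-2-yl]methanol
Product: 4 (2R,3R)-2,3-dimethyloxirane-2-carboxylic acid
Conditions: RuCl3 hydrate (2 mol%), NaIO4, CCl4/MeCN/H2O, rt
Reagents that add atoms: water, O (second carboxyl oxygen, via the aldehyde hydrate; NaIO4 is the terminal oxidant)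
Why: Catalytic ruthenium tetroxide oxidation of the primary alcohol to the acid should not open the epoxide or touch either stereocenter; the C2 descriptor becomes R only through the new priority of the carboxyl group.

Step 4
Reactants: 5 methyl (4S)-2,2-dimethyl-1,3-dioxolane-4-carboxylate
Product: 7 1-[(4S)-2,2-dimethyl-1,3-dioxolan-4-yl]ethan-1-one, via Weinreb amide 6 (not isolated)
Conditions: MeNH(OMe)·HCl, i-PrMgCl, THF, −20 °C; then MeMgBr, −20 → 0 °C; aq. NH4Cl
Reagents that add atoms: methylmagnesium bromide, C[Mg]Br; N,O-dimethylhydroxylamine hydrochloride, CNOC.Cl (its atoms are in 6 only)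
Why: Weinreb ketone synthesis, in which the chelated tetrahedral adduct of the amide with MeMgBr collapses only on work-up, so the methyl ketone should form without over-addition and without epimerising the α-alkoxy center.

Step 5
Reactants: 8 (3-bromopropoxy)(tert-butyl)dimethylsilane
Product: 9 {3-[(tert-butyldimethylsilyl)oxy]propyl}triphenylphosphonium bromide
Conditions: PPh3, MeCN, reflux
Reagents that add atoms: triphenylphosphine, c1ccc(cc1)P(c1ccccc1)c1ccccc1
Why: SN2 quaternisation of triphenylphosphine by the primary bromide gives the phosphonium salt.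

Step 6
Reactants: 9 {3-[(tert-butyldimethylsilyl)oxy]propyl}triphenylphosphonium bromide; 7 1-[(4S)-2,2-dimethyl-1,3-dioxolan-4-yl]ethan-1-one
Product: 11 tert-butyl{[(3Z)-4-[(4R)-2,2-dimethyl-1,3-dioxolan-4-yl]pent-3-en-1-yl]oxy}dimethylsilane, via phosphorus ylide 10 (not isolated)
Conditions: KN(SiMe3)2, THF, −78 → 0 °C; then 7, −78 °C → rt
Reagents that add atoms: none
Why: Wittig olefination of an α-alkoxy methyl ketone with a salt-free non-stabilised ylide, a reaction type known to give the Z-trisubstituted alkene with the alkoxy-bearing carbon (C9) cis to the new chain (C2); C9 comes unchanged from the chiral pool.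

Step 7
Reactants: 11 tert-butyl{[(3Z)-4-[(4R)-2,2-dimethyl-1,3-dioxolan-4-yl]pent-3-en-1-yl]oxy}dimethylsilane
Product: 12 (3Z)-4-[(4R)-2,2-dimethyl-1,3-dioxolan-4-yl]pent-3-en-1-ol
Conditions: Bu4NF, THF, 0 °C → rt
Reagents that add atoms: none
Why: Fluoride-mediated desilylation cleaves the primary silyl ether and leaves the acetonide untouched.

Step 8
Reactants: 12 (3Z)-4-[(4R)-2,2-dimethyl-1,3-dioxolan-4-yl]pent-3-en-1-ol
Product: 13 (3Z)-4-[(4R)-2,2-dimethyl-1,3-dioxolan-4-yl]pent-3-enal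
Conditions: Dess–Martin periodinane, NaHCO3, CH2Cl2, 0 °C; used crude
Reagents that add atoms: none
Why: Dess–Martin oxidation under buffered non-basic conditions should give the β,γ-unsaturated aldehyde without migration of the double bond into conjugation.

Step 9
Reactants: 13 (3Z)-4-[(4R)-2,2-dimethyl-1,3-dioxolan-4-yl]pent-3-enal; 14 methyl prop-2-ynoate
Product: 15 methyl (4S,6Z)-7-[(4R)-2,2-dimethyl-1,3-dioxolan-4-yl]-4-hydroxyoct-6-en-2-ynoate
Conditions: (R,R)-ProPhenol (20 mol%), Me2Zn (3 equiv), Ph3P=O (40 mol%), toluene, 4 °C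
Reagents that add atoms: none
Why: Catalytic asymmetric alkynylation with a dinuclear zinc–ProPhenol catalyst adds the zinc acetylide of 14 to one aldehyde face and sets the C3 carbinol (S) under catalyst control.

Step 10
Reactants: 15 methyl (4S,6Z)-7-[(4R)-2,2-dimethyl-1,3-dioxolan-4-yl]-4-hydroxyoct-6-en-2-ynoate
Product: 16 methyl (4S,6Z)-7-[(4R)-2,2-dimethyl-1,3-dioxolan-4-yl]-4-[(triethylsilyl)oxy]oct-6-en-2-ynoate
Conditions: Et3SiOTf, 2,6-lutidine, CH2Cl2, −78 °C
Reagents that add atoms: triethylsilyl trifluoromethanesulfonate, CC[Si](CC)(CC)OS(=O)(=O)C(F)(F)F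
Why: Silylation with the triflate and a hindered non-nucleophilic base protects the propargylic alcohol without conjugate addition to the ynoate.

Step 11
Reactants: 16 methyl (4S,6Z)-7-[(4R)-2,2-dimethyl-1,3-dioxolan-4-yl]-4-[(triethylsilyl)oxy]oct-6-en-2-ynoate
Product: 17 methyl (2Z,4S,6Z)-7-[(4R)-2,2-dimethyl-1,3-dioxolan-4-yl]-3-methyl-4-[(triethylsilyl)oxy]octa-2,6-dienoate
Conditions: Me2CuLi (from CuI and MeLi, 1:2), THF, −78 °C; MeOH quench at −78 °C, then aq. NH4Cl
Reagents that add atoms: lithium dimethylcuprate, [Li+].C[Cu-]C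
Why: syn-Carbocupration of the ynoate followed by protonation with retention should give the (Z)-β-methyl enoate in which C3 and the ester carbon (C6) are cis, which is the C4=C5 geometry of the target.

Step 12
Reactants: 17 methyl (2Z,4S,6Z)-7-[(4R)-2,2-dimethyl-1,3-dioxolan-4-yl]-3-methyl-4-[(triethylsilyl)oxy]octa-2,6-dienoate
Product: 18 (2Z,4S,6Z)-7-[(4R)-2,2-dimethyl-1,3-dioxolan-4-yl]-3-methyl-4-[(triethylsilyl)oxy]octa-2,6-dien-1-ol
Conditions: i-Bu2AlH (2.5 equiv), CH2Cl2, −78 °C; Rochelle salt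
Reagents that add atoms: none
Why: 1,2-Reduction of the conjugated ester with i-Bu2AlH gives the allylic alcohol with the Z-alkene and both protecting groups intact.

Step 13
Reactants: 18 (2Z,4S,6Z)-7-[(4R)-2,2-dimethyl-1,3-dioxolan-4-yl]-3-methyl-4-[(triethylsilyl)oxy]octa-2,6-dien-1-ol
Product: 19 (2Z,4S,6Z)-7-[(4R)-2,2-dimethyl-1,3-dioxolan-4-yl]-3-methyl-4-[(triethylsilyl)oxy]octa-2,6-dienal
Conditions: MnO2 (excess), CH2Cl2, rt
Reagents that add atoms: none
Why: Neutral MnO2 oxidation is selective for the allylic alcohol and should give the enal with the Z geometry retained.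

Step 14
Reactants: 19 (2Z,4S,6Z)-7-[(4R)-2,2-dimethyl-1,3-dioxolan-4-yl]-3-methyl-4-[(triethylsilyl)oxy]octa-2,6-dienal; 20 tert-butyldimethyl(prop-2-yn-1-yloxy)silane
Product: 21 (4R,5Z,7S,9Z)-1-[(tert-butyldimethylsilyl)oxy]-10-[(4R)-2,2-dimethyl-1,3-dioxolan-4-yl]-6-methyl-7-[(triethylsilyl)oxy]undeca-5,9-dien-2-yn-4-ol
Conditions: (S,S)-ProPhenol (20 mol%), Me2Zn (3 equiv), Ph3P=O (40 mol%), toluene, 4 °C
Reagents that add atoms: none
Why: A second zinc–ProPhenol asymmetric alkynylation, for which enals are the best substrates, adds the zinc acetylide of 20 to the enal and sets the C6 carbinol (R) under catalyst control.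

Step 15
Reactants: 21 (4R,5Z,7S,9Z)-1-[(tert-butyldimethylsilyl)oxy]-10-[(4R)-2,2-dimethyl-1,3-dioxolan-4-yl]-6-methyl-7-[(triethylsilyl)oxy]undeca-5,9-dien-2-yn-4-ol
Product: 23 (2Z,4R,5Z,7S,9Z)-1-[(tert-butyldimethylsilyl)oxy]-10-[(4R)-2,2-dimethyl-1,3-dioxolan-4-yl]-2-iodo-6-methyl-7-[(triethylsilyl)oxy]undeca-2,5,9-trien-4-ol, via cyclic alkenylaluminate 22 (not isolated)
Conditions: NaAlH2(OCH2CH2OMe)2 (Red-Al), THF, −20 → 0 °C; then I2, THF, −78 °C; aq. Na2S2O3/Rochelle salt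
Reagents that add atoms: iodine, II; NaAlH2(OCH2CH2OMe)2, [Na+].COCCO[AlH2-]OCCOC (its aluminium and alkoxide atoms are in 22 only)
Why: Hydroxyl-directed trans-hydroalumination puts hydride on the proximal alkyne carbon (C7) and aluminium on the distal one (C11) in a five-membered alkoxyaluminate, and iodinolysis with retention should give the (Z)-iodoalkene with C6 and iodine cis.

Step 16
Reactants: 23 (2Z,4R,5Z,7S,9Z)-1-[(tert-butyldimethylsilyl)oxy]-10-[(4R)-2,2-dimethyl-1,3-dioxolan-4-yl]-2-iodo-6-methyl-7-[(triethylsilyl)oxy]undeca-2,5,9-trien-4-ol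
Product: 24 (5R)-3-{[(tert-butyldimethylsilyl)oxy]methyl}-5-{(1Z,3S,5Z)-6-[(4R)-2,2-dimethyl-1,3-dioxolan-4-yl]-2-methyl-3-[(triethylsilyl)oxy]hepta-1,5-dien-1-yl}furan-2(5H)-one
Conditions: PdCl2(PPh3)2 (5 mol%), CO (1 atm), K2CO3, THF, 35 °C
Reagents that add atoms: carbon monoxide, [C-]#[O+]
Why: Palladium-catalysed carbonylative lactonisation (oxidative addition of the vinyl iodide to zerovalent palladium, CO insertion, capture of the acylpalladium by the cis C6 hydroxyl) closes the butenolide with C6 unchanged.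

Step 17
Reactants: 24 (5R)-3-{[(tert-butyldimethylsilyl)oxy]methyl}-5-{(1Z,3S,5Z)-6-[(4R)-2,2-dimethyl-1,3-dioxolan-4-yl]-2-methyl-3-[(triethylsilyl)oxy]hepta-1,5-dien-1-yl}furan-2(5H)-one
Product: 25 (5R)-3-{[(tert-butyldimethylsilyl)oxy]methyl}-5-{(1Z,3S,5Z)-6-[(4R)-2,2-dimethyl-1,3-dioxolan-4-yl]-3-hydroxy-2-methylhepta-1,5-dien-1-yl}furan-2(5H)-one
Conditions: HF·pyridine, pyridine, THF, 0 °C
Reagents that add atoms: none
Why: Selective desilylation, since buffered HF·pyridine should cleave the secondary triethylsilyl ether much faster than the primary tert-butyldimethylsilyl ether and spare the acetonide.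

Step 18
Reactants: 25 (5R)-3-{[(tert-butyldimethylsilyl)oxy]methyl}-5-{(1Z,3S,5Z)-6-[(4R)-2,2-dimethyl-1,3-dioxolan-4-yl]-3-hydroxy-2-methylhepta-1,5-dien-1-yl}furan-2(5H)-one
Product: 26 (5R)-5-{(1Z,3S,5Z)-3-acetoxy-6-[(4R)-2,2-dimethyl-1,3-dioxolan-4-yl]-2-methylhepta-1,5-dien-1-yl}-3-{[(tert-butyldimethylsilyl)oxy]methyl}furan-2(5H)-one
Conditions: Ac2O, pyridine, DMAP (cat.), CH2Cl2, 0 °C
Reagents that add atoms: acetic anhydride, CC(=O)OC(C)=O
Why: DMAP-catalysed acylation installs the C3 acetate with retention at C3.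

Step 19
Reactants: 26 (5R)-5-{(1Z,3S,5Z)-3-acetoxy-6-[(4R)-2,2-dimethyl-1,3-dioxolan-4-yl]-2-methylhepta-1,5-dien-1-yl}-3-{[(tert-butyldimethylsilyl)oxy]methyl}furan-2(5H)-one
Product: 27 (5R)-5-[(1Z,3S,5Z,7R)-3-acetoxy-7,8-dihydroxy-2,6-dimethylocta-1,5-dien-1-yl]-3-(hydroxymethyl)furan-2(5H)-one
Conditions: AcOH/THF/H2O (3:1:1), 40 °C
Reagents that add atoms: none
Why: Acid-catalysed acetal hydrolysis and desilylation remove the acetonide and the primary allylic silyl ether in one operation, while the acetate and the lactone should survive.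

Step 20
Reactants: 27 (5R)-5-[(1Z,3S,5Z,7R)-3-acetoxy-7,8-dihydroxy-2,6-dimethylocta-1,5-dien-1-yl]-3-(hydroxymethyl)furan-2(5H)-one
Product: 28 (5R)-5-[(1Z,3S,5Z,7R)-3-acetoxy-7-hydroxy-2,6-dimethyl-8-[(triethylsilyl)oxy]octa-1,5-dien-1-yl]-3-{[(triethylsilyl)oxy]methyl}furan-2(5H)-one
Conditions: Et3SiCl (2.1 equiv), imidazole, CH2Cl2, −40 → −20 °C
Reagents that add atoms: chlorotriethylsilane, CC[Si](CC)(CC)Cl
Why: Kinetic silylation at low temperature should discriminate the two primary hydroxyls from the more hindered secondary allylic C9 hydroxyl.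

Step 21
Reactants: 28 (5R)-5-[(1Z,3S,5Z,7R)-3-acetoxy-7-hydroxy-2,6-dimethyl-8-[(triethylsilyl)oxy]octa-1,5-dien-1-yl]-3-{[(triethylsilyl)oxy]methyl}furan-2(5H)-one; 4 (2R,3R)-2,3-dimethyloxirane-2-carboxylic acid
Product: 30 (5R)-5-[(1Z,3S,5Z,7R)-3-acetoxy-7-{[(2R,3R)-2,3-dimethyloxirane-2-carbonyl]oxy}-2,6-dimethyl-8-[(triethylsilyl)oxy]octa-1,5-dien-1-yl]-3-{[(triethylsilyl)oxy]methyl}furan-2(5H)-one, via mixed anhydride 29 (not isolated)
Conditions: 4, 2,4,6-trichlorobenzoyl chloride, Et3N, THF, rt; then 28, DMAP, toluene, 0 °C → rt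
Reagents that add atoms: 2,4,6-trichlorobenzoyl chloride, O=C(Cl)c1c(Cl)cc(Cl)cc1Cl (its atoms are in 29 only)
Why: Yamaguchi esterification, a method suited to α,α-disubstituted acids, acylates the secondary C9 hydroxyl with retention at C9 and at both epoxide carbons.

Step 22
Reactants: 30 (5R)-5-[(1Z,3S,5Z,7R)-3-acetoxy-7-{[(2R,3R)-2,3-dimethyloxirane-2-carbonyl]oxy}-2,6-dimethyl-8-[(triethylsilyl)oxy]octa-1,5-dien-1-yl]-3-{[(triethylsilyl)oxy]methyl}furan-2(5H)-one
Product: 31 (5R)-5-[(1Z,3S,5Z,7R)-3-acetoxy-7-{[(2R,3R)-2,3-dimethyloxirane-2-carbonyl]oxy}-8-hydroxy-2,6-dimethylocta-1,5-dien-1-yl]-3-(hydroxymethyl)furan-2(5H)-one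
Conditions: PPTS (cat.), MeOH/CH2Cl2, 0 °C
Reagents that add atoms: none
Why: Mild acid-catalysed methanolysis removes both primary triethylsilyl ethers and should neither open the epoxide nor cleave the esters.

Step 23
Reactants: 31 (5R)-5-[(1Z,3S,5Z,7R)-3-acetoxy-7-{[(2R,3R)-2,3-dimethyloxirane-2-carbonyl]oxy}-8-hydroxy-2,6-dimethylocta-1,5-dien-1-yl]-3-(hydroxymethyl)furan-2(5H)-one
Product: 32 (5R)-5-[(1Z,3S,5Z,7R)-3-acetoxy-7-{[(2R,3R)-2,3-dimethyloxirane-2-carbonyl]oxy}-8-hydroxy-2,6-dimethylocta-1,5-dien-1-yl]-3-(bromomethyl)furan-2(5H)-one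
Conditions: NBS, Me2S, CH2Cl2, −20 → 0 °C
Reagents that add atoms: N-bromosuccinimide, O=C1CCC(=O)N1Br
Why: Corey–Kim bromination converts allylic alcohols into allylic bromides by SN2 displacement of the alkoxysulfonium group under neutral conditions and should leave the saturated primary C8 alcohol unchanged.

Step 24
Reactants: 32 (5R)-5-[(1Z,3S,5Z,7R)-3-acetoxy-7-{[(2R,3R)-2,3-dimethyloxirane-2-carbonyl]oxy}-8-hydroxy-2,6-dimethylocta-1,5-dien-1-yl]-3-(bromomethyl)furan-2(5H)-one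
Product: 33 (5R)-5-[(1Z,3S,5Z,7R)-3-acetoxy-7-{[(2R,3R)-2,3-dimethyloxirane-2-carbonyl]oxy}-2,6-dimethyl-8-oxoocta-1,5-dien-1-yl]-3-(bromomethyl)furan-2(5H)-one
Conditions: Dess–Martin periodinane, NaHCO3, CH2Cl2, 0 °C; used crude
Reagents that add atoms: none
Why: Dess–Martin oxidation gives the α-acyloxy aldehyde under non-basic conditions, so the epimerisable C9 center and the allylic bromide should be preserved.

Step 25
Reactants: 33 (5R)-5-[(1Z,3S,5Z,7R)-3-acetoxy-7-{[(2R,3R)-2,3-dimethyloxirane-2-carbonyl]oxy}-2,6-dimethyl-8-oxoocta-1,5-dien-1-yl]-3-(bromomethyl)furan-2(5H)-one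
Product: 35 CNP0137407.10 [(3S,6R,7R,8R,9R,1(10)Z,4Z)-3-acetoxy-9-{[(2R,3R)-2,3-dimethyloxirane-2-carbonyl]oxy}-8-hydroxygermacra-1(10),4,11(13)-trien-12,6-olide], via allylchromium species 34 (not isolated)
Conditions: CrCl2 (10 equiv), THF/DMF, rt, syringe-pump addition of 33 over 12 h (final about 1 mM); aq. NH4Cl
Reagents that add atoms: CrCl2, Cl[Cr]Cl (its atoms are in 34 only)
Why: Two equivalents of CrCl2 reduce the allylic C13–Br bond to the allylchromium species 34, whose γ-carbon C7 adds to the C8 aldehyde through a six-membered chair (Zimmerman–Traxler) transition state with allylic transposition, so that C7–C8 forms, the C7=C11 double bond moves to C11=C13 and the chromium alkoxide is hydrolysed on work-up. The closest known reaction type is the divalent-chromium (Nozaki–Hiyama–Kishi) allylation of aldehydes with 3-(bromomethyl)furan-2(5H)-ones, which gives β-(hydroxyalkyl)-α-methylene-γ-butyrolactones, together with Nozaki–Hiyama–Kishi allylations that close ten-membered germacranolide rings. The ten-membered carbocycle closes in a 10-exo-trig mode at the aldehyde carbon (SE2′ at the allylmetal); the lactone ring is already present. C7 is controlled by C6, the aldehyde being delivered to the butenolide face anti to the C5 alkenyl substituent (trans-fused lactone), and C8 is controlled by the chair, in which the ring-fixed E-type position of C6 and an equatorial C9 lead to the anti C7/C8 relationship (8R). The step needs intramolecular over intermolecular allylation, which slow addition to excess CrCl2 at high dilution and the two chain-folding Z-alkenes should secure, γ- over α-attack, which the cyclic transition state secures, and chemoselectivity for the allylic bromide over the acetate, the epoxy ester and the lactone, which is typical of CrCl2. The required aldehyde face is opposite to the one a Felkin–Anh analysis of the C9 acyloxy center would favour, so the outcome rests on the butenolide-face and chair preferences dominating once C10 must lie inside the forming ring.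

**Compound list**

1 | angelic acid, (2Z)-2-methylbut-2-enoic acid | C/C=C(/C)C(=O)O | starting material
2 | (2Z)-2-methylbut-2-en-1-ol | C/C=C(/C)CO | intermediate
3 | [(2S,3R)-2,3-dimethyloxiran-2-yl]methanol | OC[C@]1(C)O[C@@H]1C | intermediate
4 | (2R,3R)-2,3-dimethyloxirane-2-carboxylic acid | OC(=O)[C@]1(C)O[C@@H]1C | intermediate
5 | methyl (4S)-2,2-dimethyl-1,3-dioxolane-4-carboxylate | COC(=O)[C@@H]1COC(C)(C)O1 | starting material
6 | (4S)-N-methoxy-N,2,2-trimethyl-1,3-dioxolane-4-carboxamide | CON(C)C(=O)[C@@H]1COC(C)(C)O1 | intermediate (not isolated)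
7 | 1-[(4S)-2,2-dimethyl-1,3-dioxolan-4-yl]ethan-1-one | CC(=O)[C@@H]1COC(C)(C)O1 | intermediate
8 | (3-bromopropoxy)(tert-butyl)dimethylsilane | CC(C)(C)[Si](C)(C)OCCCBr | starting material
9 | {3-[(tert-butyldimethylsilyl)oxy]propyl}triphenylphosphonium bromide | CC(C)(C)[Si](C)(C)OCCC[P+](c1ccccc1)(c1ccccc1)c1ccccc1.[Br-] | intermediate
10 | {3-[(tert-butyldimethylsilyl)oxy]propylidene}triphenylphosphorane | CC(C)(C)[Si](C)(C)OCCC=P(c1ccccc1)(c1ccccc1)c1ccccc1 | intermediate (not isolated)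
11 | tert-butyl{[(3Z)-4-[(4R)-2,2-dimethyl-1,3-dioxolan-4-yl]pent-3-en-1-yl]oxy}dimethylsilane | CC(C)(C)[Si](C)(C)OCC/C=C(/C)[C@@H]1COC(C)(C)O1 | intermediate
12 | (3Z)-4-[(4R)-2,2-dimethyl-1,3-dioxolan-4-yl]pent-3-en-1-ol | OCC/C=C(/C)[C@@H]1COC(C)(C)O1 | intermediate
13 | (3Z)-4-[(4R)-2,2-dimethyl-1,3-dioxolan-4-yl]pent-3-enal | O=CC/C=C(/C)[C@@H]1COC(C)(C)O1 | intermediate
14 | methyl prop-2-ynoate (methyl propiolate) | C#CC(=O)OC | starting material
15 | methyl (4S,6Z)-7-[(4R)-2,2-dimethyl-1,3-dioxolan-4-yl]-4-hydroxyoct-6-en-2-ynoate | COC(=O)C#C[C@@H](O)C/C=C(/C)[C@@H]1COC(C)(C)O1 | intermediate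
16 | methyl (4S,6Z)-7-[(4R)-2,2-dimethyl-1,3-dioxolan-4-yl]-4-[(triethylsilyl)oxy]oct-6-en-2-ynoate | COC(=O)C#C[C@@H](O[Si](CC)(CC)CC)C/C=C(/C)[C@@H]1COC(C)(C)O1 | intermediate
17 | methyl (2Z,4S,6Z)-7-[(4R)-2,2-dimethyl-1,3-dioxolan-4-yl]-3-methyl-4-[(triethylsilyl)oxy]octa-2,6-dienoate | COC(=O)/C=C(/C)[C@@H](O[Si](CC)(CC)CC)C/C=C(/C)[C@@H]1COC(C)(C)O1 | intermediate
18 | (2Z,4S,6Z)-7-[(4R)-2,2-dimethyl-1,3-dioxolan-4-yl]-3-methyl-4-[(triethylsilyl)oxy]octa-2,6-dien-1-ol | OC/C=C(/C)[C@@H](O[Si](CC)(CC)CC)C/C=C(/C)[C@@H]1COC(C)(C)O1 | intermediate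
19 | (2Z,4S,6Z)-7-[(4R)-2,2-dimethyl-1,3-dioxolan-4-yl]-3-methyl-4-[(triethylsilyl)oxy]octa-2,6-dienal | O=C/C=C(/C)[C@@H](O[Si](CC)(CC)CC)C/C=C(/C)[C@@H]1COC(C)(C)O1 | intermediate
20 | tert-butyldimethyl(prop-2-yn-1-yloxy)silane | C#CCO[Si](C)(C)C(C)(C)C | starting material
21 | (4R,5Z,7S,9Z)-1-[(tert-butyldimethylsilyl)oxy]-10-[(4R)-2,2-dimethyl-1,3-dioxolan-4-yl]-6-methyl-7-[(triethylsilyl)oxy]undeca-5,9-dien-2-yn-4-ol | CC(C)(C)[Si](C)(C)OCC#C[C@H](O)/C=C(/C)[C@@H](O[Si](CC)(CC)CC)C/C=C(/C)[C@@H]1COC(C)(C)O1 | intermediate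
22 | sodium cyclic alkenyl(alkoxy)bis(2-methoxyethoxy)aluminate of 21 (Al bonded to C11 and to the C6 oxygen) | COCCO[Al-]1(OCCOC)O[C@H](/C=C(/C)[C@@H](O[Si](CC)(CC)CC)C/C=C(/C)[C@@H]2COC(C)(C)O2)C=C1CO[Si](C)(C)C(C)(C)C.[Na+] | intermediate (not isolated)
23 | (2Z,4R,5Z,7S,9Z)-1-[(tert-butyldimethylsilyl)oxy]-10-[(4R)-2,2-dimethyl-1,3-dioxolan-4-yl]-2-iodo-6-methyl-7-[(triethylsilyl)oxy]undeca-2,5,9-trien-4-ol | CC(C)(C)[Si](C)(C)OC/C(I)=C/[C@H](O)/C=C(/C)[C@@H](O[Si](CC)(CC)CC)C/C=C(/C)[C@@H]1COC(C)(C)O1 | intermediate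
24 | (5R)-3-{[(tert-butyldimethylsilyl)oxy]methyl}-5-{(1Z,3S,5Z)-6-[(4R)-2,2-dimethyl-1,3-dioxolan-4-yl]-2-methyl-3-[(triethylsilyl)oxy]hepta-1,5-dien-1-yl}furan-2(5H)-one | O=C1O[C@H](/C=C(/C)[C@@H](O[Si](CC)(CC)CC)C/C=C(/C)[C@@H]2COC(C)(C)O2)C=C1CO[Si](C)(C)C(C)(C)C | intermediate
25 | (5R)-3-{[(tert-butyldimethylsilyl)oxy]methyl}-5-{(1Z,3S,5Z)-6-[(4R)-2,2-dimethyl-1,3-dioxolan-4-yl]-3-hydroxy-2-methylhepta-1,5-dien-1-yl}furan-2(5H)-one | O=C1O[C@H](/C=C(/C)[C@@H](O)C/C=C(/C)[C@@H]2COC(C)(C)O2)C=C1CO[Si](C)(C)C(C)(C)C | intermediate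
26 | (5R)-5-{(1Z,3S,5Z)-3-acetoxy-6-[(4R)-2,2-dimethyl-1,3-dioxolan-4-yl]-2-methylhepta-1,5-dien-1-yl}-3-{[(tert-butyldimethylsilyl)oxy]methyl}furan-2(5H)-one | O=C1O[C@H](/C=C(/C)[C@@H](OC(C)=O)C/C=C(/C)[C@@H]2COC(C)(C)O2)C=C1CO[Si](C)(C)C(C)(C)C | intermediate
27 | (5R)-5-[(1Z,3S,5Z,7R)-3-acetoxy-7,8-dihydroxy-2,6-dimethylocta-1,5-dien-1-yl]-3-(hydroxymethyl)furan-2(5H)-one | O=C1O[C@H](/C=C(/C)[C@@H](OC(C)=O)C/C=C(/C)[C@@H](O)CO)C=C1CO | intermediate
28 | (5R)-5-[(1Z,3S,5Z,7R)-3-acetoxy-7-hydroxy-2,6-dimethyl-8-[(triethylsilyl)oxy]octa-1,5-dien-1-yl]-3-{[(triethylsilyl)oxy]methyl}furan-2(5H)-one | O=C1O[C@H](/C=C(/C)[C@@H](OC(C)=O)C/C=C(/C)[C@@H](O)CO[Si](CC)(CC)CC)C=C1CO[Si](CC)(CC)CC | intermediate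
29 | (2R,3R)-2,3-dimethyloxirane-2-carboxylic 2,4,6-trichlorobenzoic anhydride | O=C(OC(=O)[C@]1(C)O[C@@H]1C)c1c(Cl)cc(Cl)cc1Cl | intermediate (not isolated)
30 | (5R)-5-[(1Z,3S,5Z,7R)-3-acetoxy-7-{[(2R,3R)-2,3-dimethyloxirane-2-carbonyl]oxy}-2,6-dimethyl-8-[(triethylsilyl)oxy]octa-1,5-dien-1-yl]-3-{[(triethylsilyl)oxy]methyl}furan-2(5H)-one | O=C1O[C@H](/C=C(/C)[C@@H](OC(C)=O)C/C=C(/C)[C@@H](OC(=O)[C@]2(C)O[C@@H]2C)CO[Si](CC)(CC)CC)C=C1CO[Si](CC)(CC)CC | intermediate
31 | (5R)-5-[(1Z,3S,5Z,7R)-3-acetoxy-7-{[(2R,3R)-2,3-dimethyloxirane-2-carbonyl]oxy}-8-hydroxy-2,6-dimethylocta-1,5-dien-1-yl]-3-(hydroxymethyl)furan-2(5H)-one | O=C1O[C@H](/C=C(/C)[C@@H](OC(C)=O)C/C=C(/C)[C@@H](OC(=O)[C@]2(C)O[C@@H]2C)CO)C=C1CO | intermediate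
32 | (5R)-5-[(1Z,3S,5Z,7R)-3-acetoxy-7-{[(2R,3R)-2,3-dimethyloxirane-2-carbonyl]oxy}-8-hydroxy-2,6-dimethylocta-1,5-dien-1-yl]-3-(bromomethyl)furan-2(5H)-one | O=C1O[C@H](/C=C(/C)[C@@H](OC(C)=O)C/C=C(/C)[C@@H](OC(=O)[C@]2(C)O[C@@H]2C)CO)C=C1CBr | intermediate
33 | (5R)-5-[(1Z,3S,5Z,7R)-3-acetoxy-7-{[(2R,3R)-2,3-dimethyloxirane-2-carbonyl]oxy}-2,6-dimethyl-8-oxoocta-1,5-dien-1-yl]-3-(bromomethyl)furan-2(5H)-one | O=C1O[C@H](/C=C(/C)[C@@H](OC(C)=O)C/C=C(/C)[C@@H](OC(=O)[C@]2(C)O[C@@H]2C)C=O)C=C1CBr | intermediate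
34 | allylchromium dichloride derived from 33 (CrCl2 group on the exocyclic CH2, C13) | O=C1O[C@H](/C=C(/C)[C@@H](OC(C)=O)C/C=C(/C)[C@@H](OC(=O)[C@]2(C)O[C@@H]2C)C=O)C=C1C[Cr](Cl)Cl | intermediate (not isolated)
35 | CNP0137407.10, (3S,6R,7R,8R,9R,1(10)Z,4Z)-3-acetoxy-9-{[(2R,3R)-2,3-dimethyloxirane-2-carbonyl]oxy}-8-hydroxygermacra-1(10),4,11(13)-trien-12,6-olide | C=C1C(=O)O[C@@H]2/C=C(/C)[C@@H](OC(C)=O)C/C=C(/C)[C@@H](OC(=O)[C@]3(C)O[C@@H]3C)[C@H](O)[C@@H]12 | target

**Totals and risks**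

Total step count: 25. Longest linear sequence: 21 steps (step 4 and steps 6–25, from 5).

Steps most likely to fail:

1. Step 25. The allylchromium species may add to the aldehyde of a second molecule faster than to its own (oligomers). Divalent chromium may attack the epoxy ester or the α-acyloxy aldehyde by electron transfer. The ring may also close through the Felkin-preferred aldehyde face and give the C8 epimer. Fallback: the transient allylchromium is replaced by an isolable allylboronate, so that ring closure becomes a reagent-free thermal allylboration that can be run at any dilution. It sets out from bromide 32. Miyaura-type allylic borylation (B2pin2, Pd2(dba)3 cat., toluene/DMSO, rt) should give the pinacol allylboronate alcohol F1, and Dess–Martin oxidation the boronate aldehyde F2. Heating F2 in toluene (80–100 °C, about 1 mM) should close the ring through the same γ-selective chair, and hydrolysis of the cyclic borate (aq. NaHCO3/triethanolamine) brings the route back at 35.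

2. Step 15. The alkenylaluminate 22 carries a β-silyloxy group and may eliminate silyloxide to give an allene, and hydride may be delivered with incomplete regiocontrol. Fallback: the aluminium hydride is replaced by a ruthenium-catalysed trans-hydrosilylation, which does not form a species prone to β-elimination. It sets out from 21. [Cp*Ru(MeCN)3]PF6 (cat.) and Et3SiH in CH2Cl2 should place silicon on the alkyne carbon distal to the hydroxyl with trans addition, giving the (Z)-vinylsilane F3. Iododesilylation with retention (N-iodosuccinimide, hexafluoroisopropanol, 0 °C) brings the route back at 23.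

3. Step 9. The β,γ-unsaturated aldehyde 13 may isomerise into conjugation under the basic zinc conditions, and facial selectivity on an unbranched aliphatic aldehyde may be poor. Fallback: catalyst-controlled addition is replaced by unselective addition followed by reagent-controlled reduction. It sets out from 13. The lithium acetylide of 14 (LiN(SiMe3)2, THF, −78 °C) should give 15 together with its C4 epimer, methyl (4R,6Z)-7-[(4R)-2,2-dimethyl-1,3-dioxolan-4-yl]-4-hydroxyoct-6-en-2-ynoate F4. The mixture is oxidised (Dess–Martin periodinane) to the ynone, methyl (6Z)-7-[(4R)-2,2-dimethyl-1,3-dioxolan-4-yl]-4-oxooct-6-en-2-ynoate F5. Midland reduction of F5 with (S)-Alpine-Borane (from (−)-α-pinene) brings the route back at 15.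

Further compounds
F1 | step 25 | (5R)-5-[(1Z,3S,5Z,7R)-3-acetoxy-7-{[(2R,3R)-2,3-dimethyloxirane-2-carbonyl]oxy}-8-hydroxy-2,6-dimethylocta-1,5-dien-1-yl]-3-[(4,4,5,5-tetramethyl-1,3,2-dioxaborolan-2-yl)methyl]furan-2(5H)-one | O=C1O[C@H](/C=C(/C)[C@@H](OC(C)=O)C/C=C(/C)[C@@H](OC(=O)[C@]2(C)O[C@@H]2C)CO)C=C1CB1OC(C)(C)C(C)(C)O1
F2 | step 25 | (5R)-5-[(1Z,3S,5Z,7R)-3-acetoxy-7-{[(2R,3R)-2,3-dimethyloxirane-2-carbonyl]oxy}-2,6-dimethyl-8-oxoocta-1,5-dien-1-yl]-3-[(4,4,5,5-tetramethyl-1,3,2-dioxaborolan-2-yl)methyl]furan-2(5H)-one | O=C1O[C@H](/C=C(/C)[C@@H](OC(C)=O)C/C=C(/C)[C@@H](OC(=O)[C@]2(C)O[C@@H]2C)C=O)C=C1CB1OC(C)(C)C(C)(C)O1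
F3 | step 15 | (2Z,4R,5Z,7S,9Z)-1-[(tert-butyldimethylsilyl)oxy]-10-[(4R)-2,2-dimethyl-1,3-dioxolan-4-yl]-6-methyl-2-(triethylsilyl)-7-[(triethylsilyl)oxy]undeca-2,5,9-trien-4-ol | CC(C)(C)[Si](C)(C)OC/C([Si](CC)(CC)CC)=C/[C@H](O)/C=C(/C)[C@@H](O[Si](CC)(CC)CC)C/C=C(/C)[C@@H]1COC(C)(C)O1
F4 | step 9 | methyl (4R,6Z)-7-[(4R)-2,2-dimethyl-1,3-dioxolan-4-yl]-4-hydroxyoct-6-en-2-ynoate | COC(=O)C#C[C@H](O)C/C=C(/C)[C@@H]1COC(C)(C)O1
F5 | step 9 | methyl (6Z)-7-[(4R)-2,2-dimethyl-1,3-dioxolan-4-yl]-4-oxooct-6-en-2-ynoate | COC(=O)C#CC(=O)C/C=C(/C)[C@@H]1COC(C)(C)O1
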